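The O1–C2 bond of the dihydrofuran ring (ring B) is the disconnection on which the route rests. C2 is benzylic and sits para to the C4' oxygen of the trioxygenated aryl ring. When that oxygen is kept as an OH, a two-electron oxidation turns the unit into a p-quinone methide with C2 as its exocyclic carbon, and the ring A hydroxyl on C7a adds to it. One operation thus closes ring B and sets C2 trans to the C3 methyl. The precursor is an open-chain (R)-1,2-diarylpropane: ring A has a free ortho OH and a silylated para OH, the other ring is 4-hydroxy-3,5-dimethoxyphenyl. C3 comes from asymmetric hydrogenation, C5 from a late reagent-controlled hydroxylative dearomatisation.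

Key step: step 9

Assumption: the sense of induction of the (S)-configured iridium catalyst in step 7 is taken over from the parent (E)-1,2-diphenylpropene, and the (R)-configured iodyl reagent in step 14 is taken to be the one matched to the required C5 face; should a pilot run show the opposite sense, the antipode is used and nothing else changes.

Step 1
Reactants: 1 4-bromo-2,6-dimethoxyphenol
Product: 2 2-(benzyloxy)-5-bromo-1,3-dimethoxybenzene
Conditions: BnBr, K2CO3, DMF, rt
Reagents that add atoms: benzyl bromide, BrCc1ccccc1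
Why: Williamson etherification of the acidic 2,6-dimethoxyphenol masks the hydroxyl that would otherwise interfere in the metal-catalysed steps and in the hydrogenation.

Step 2
Reactants: 2 2-(benzyloxy)-5-bromo-1,3-dimethoxybenzene
Product: 3 2-(benzyloxy)-1,3-dimethoxy-5-(prop-1-yn-1-yl)benzene
Conditions: propyne (solution in THF, excess), Pd(PhCN)2Cl2 (cat.), P(t-Bu)3 (cat.), CuI (cat.), i-Pr2NH, dioxane, rt, sealed vessel
Reagents that add atoms: propyne, CC#C
Why: Sonogashira coupling, in which the bulky electron-rich phosphine allows oxidative addition into the electron-rich aryl bromide at room temperature and the terminal alkyne can couple only once.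

Step 3
Reactants: 3 2-(benzyloxy)-1,3-dimethoxy-5-(prop-1-yn-1-yl)benzene
Product: 4 2-[(Z)-1-(4-(benzyloxy)-3,5-dimethoxyphenyl)prop-1-en-2-yl]-4,4,5,5-tetramethyl-1,3,2-dioxaborolane (aryl and methyl cis, aryl trans to boron)
Conditions: B2pin2, CuCl (cat.), NaOt-Bu (cat.), P(p-tol)3 (cat.), MeOH (2 equiv), THF, rt
Reagents that add atoms: bis(pinacolato)diboron, CC1(C)OB(OC1(C)C)B1OC(C)(C)C(C)(C)O1
Why: Copper-catalysed borylcupration and protonation (formal hydroboration) of a 1-aryl-1-alkyne is a syn addition that places boron on the methyl-bearing carbon and copper on the aryl-stabilised carbon, so one geometrically defined alkenyl boronate should result.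

Step 4
Reactants: 5 4-bromobenzene-1,3-diol (4-bromoresorcinol)
Product: 6 2-bromo-5-[(triisopropylsilyl)oxy]phenol
Conditions: TIPSCl (1.0 equiv), imidazole, CH2Cl2, -20 to 0 °C
Reagents that add atoms: chlorotriisopropylsilane, CC(C)[Si](Cl)(C(C)C)C(C)C
Why: Silyl ether formation with the bulky chlorosilane should select the unhindered hydroxyl para to bromine over the one flanked by bromine, which differentiates the two ring A oxygens on cheap material at the outset.

Step 5
Reactants: 6 2-bromo-5-[(triisopropylsilyl)oxy]phenol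
Product: 7 [3-(benzyloxy)-4-bromophenoxy]triisopropylsilane
Conditions: BnBr, K2CO3, acetone, 50 °C
Reagents that add atoms: benzyl bromide, BrCc1ccccc1
Why: Williamson etherification under mild carbonate conditions caps the future O1 with the same group as the syringyl oxygen while leaving the aryl silyl ether intact.

Step 6
Reactants: 4 2-[(Z)-1-(4-(benzyloxy)-3,5-dimethoxyphenyl)prop-1-en-2-yl]-4,4,5,5-tetramethyl-1,3,2-dioxaborolane; 7 [3-(benzyloxy)-4-bromophenoxy]triisopropylsilane
Product: 8 {3-(benzyloxy)-4-[(E)-1-(4-(benzyloxy)-3,5-dimethoxyphenyl)prop-1-en-2-yl]phenoxy}triisopropylsilane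
Conditions: Pd(OAc)2 (cat.), SPhos (cat.), K3PO4, toluene/H2O, 80 °C
Reagents that add atoms: none
Why: Suzuki–Miyaura coupling proceeds with retention of alkene geometry and the dialkylbiarylphosphine copes with the ortho-substituted electron-rich bromide, so the (E)-alpha-methylstilbene should be obtained as a single isomer, which a dehydration route would not guarantee.

Step 7
Reactants: 8 {3-(benzyloxy)-4-[(E)-1-(4-(benzyloxy)-3,5-dimethoxyphenyl)prop-1-en-2-yl]phenoxy}triisopropylsilane
Product: 9 (R)-{3-(benzyloxy)-4-[1-(4-(benzyloxy)-3,5-dimethoxyphenyl)propan-2-yl]phenoxy}triisopropylsilane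
Conditions: H2 (50 bar), [Ir(cod)((S)-tBu-PHOX)]BArF (1 mol%; tBu-PHOX = 4-tert-butyl-2-[2-(diphenylphosphanyl)phenyl]-4,5-dihydrooxazole, BArF = B[3,5-(CF3)2C6H3]4), CH2Cl2, rt
Reagents that add atoms: none
Why: Iridium-catalysed asymmetric hydrogenation of an unfunctionalised trisubstituted aryl alkene, for which (E)-1,2-diarylpropenes are the standard substrate class, should deliver hydrogen to one enantioface and set the methyl-bearing benzylic centre (the later C3) as R without touching the benzyl or silyl ethers.

Step 8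
Reactants: 9 (R)-{3-(benzyloxy)-4-[1-(4-(benzyloxy)-3,5-dimethoxyphenyl)propan-2-yl]phenoxy}triisopropylsilane
Product: 10 (R)-2-[1-(4-hydroxy-3,5-dimethoxyphenyl)propan-2-yl]-5-[(triisopropylsilyl)oxy]phenol
Conditions: H2 (1 atm), Pd/C (10%), EtOAc/EtOH, rt
Reagents that add atoms: none
Why: Hydrogenolysis of the two aryl benzyl ethers frees both phenols needed next in one operation, and neither the silyl ether nor the stereocentre, which carries no heteroatom, is affected.

Step 9
Reactants: 10 (R)-2-[1-(4-hydroxy-3,5-dimethoxyphenyl)propan-2-yl]-5-[(triisopropylsilyl)oxy]phenol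
Product: 12 2,6-dimethoxy-4-{(2S,3S)-3-methyl-6-[(triisopropylsilyl)oxy]-2,3-dihydrobenzofuran-2-yl}phenol, via p-quinone methide 11 (not isolated)
Conditions: Ag2O (1.3 equiv), CH2Cl2, rt, dark
Reagents that add atoms: none
Why: Ag2O takes two electrons and the C2 proton from the 4-alkyl-2,6-dimethoxyphenol to give p-quinone methide 11 with C2 as its exocyclic carbon, and the C7a hydroxyl of ring A then adds to C2 in a 1,6-addition that restores the aromatic ring and forms O1–C2. The closest known reaction type is the Ag2O-mediated formation of p-quinone methides from 4-alkyl-2,6-dimethoxyphenols and their intramolecular capture by a phenol, the ring-forming event when phenylcoumarans arise by oxidative coupling of propenylphenols. Ring B closes in the 5-exo-trig mode, since the attacked carbon C2 lies inside the new ring and its double-bond partner outside. The new stereocentre C2 is controlled by the C3 methyl group: the planar quinone methide is attacked so that the aryl group ends up trans to the methyl, and because the addition can revert through 11 the trans (2S,3S) isomer should also be the thermodynamic outcome. The step needs oxidation at the syringyl phenol only, which its two ortho methoxy groups and para alkyl group secure, whereas the ring A phenol carries its second oxygen meta and cannot form a quinone. The silyl ether on the C6 oxygen leaves O1 as the only internal nucleophile, and a small excess of oxidant at room temperature should avoid re-oxidation of 12 towards the aromatic benzofuran.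

Step 10
Reactants: 12 2,6-dimethoxy-4-{(2S,3S)-3-methyl-6-[(triisopropylsilyl)oxy]-2,3-dihydrobenzofuran-2-yl}phenol
Product: 13 triisopropyl{[(2S,3S)-3-methyl-2-(3,4,5-trimethoxyphenyl)-2,3-dihydrobenzofuran-6-yl]oxy}silane
Conditions: MeI, K2CO3, acetone, 40 °C
Reagents that add atoms: iodomethane, CI
Why: Williamson O-methylation of the only free hydroxyl completes the trimethoxyphenyl ring under mild carbonate conditions that phenolic phenylcoumarans and aryl triisopropylsilyl ethers tolerate, and it removes the phenol through which ring B could reopen.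

Step 11
Reactants: 13 triisopropyl{[(2S,3S)-3-methyl-2-(3,4,5-trimethoxyphenyl)-2,3-dihydrobenzofuran-6-yl]oxy}silane
Product: 14 (2S,3S)-3-methyl-2-(3,4,5-trimethoxyphenyl)-2,3-dihydrobenzofuran-6-ol
Conditions: TBAF, AcOH (1 equiv each), THF, 0 °C
Reagents that add atoms: none
Why: Fluoride-mediated cleavage of the aryl silyl ether, buffered with acetic acid to keep the medium near neutral, frees the C6 phenol that directs the next two steps and is later dearomatised.

Step 12
Reactants: 14 (2S,3S)-3-methyl-2-(3,4,5-trimethoxyphenyl)-2,3-dihydrobenzofuran-6-ol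
Product: 15 (2S,3S)-5-bromo-3-methyl-2-(3,4,5-trimethoxyphenyl)-2,3-dihydrobenzofuran-6-ol
Conditions: NBS (1.0 equiv), CH2Cl2, -40 to -10 °C, dark
Reagents that add atoms: N-bromosuccinimide, O=C1CCC(=O)N1Br
Why: Electrophilic aromatic bromination is carried out on the free phenol because C5, ortho to the hydroxyl and para to O1, should then react far faster than C7, which is wedged between two oxygens, and than the trimethoxyphenyl ring, which has no free hydroxyl.

Step 13
Reactants: 15 (2S,3S)-5-bromo-3-methyl-2-(3,4,5-trimethoxyphenyl)-2,3-dihydrobenzofuran-6-ol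
Product: 16 (2S,3S)-5-allyl-3-methyl-2-(3,4,5-trimethoxyphenyl)-2,3-dihydrobenzofuran-6-ol
Conditions: allyltributylstannane, Pd(PPh3)4 (cat.), DMF, 90 °C
Reagents that add atoms: allyltributylstannane, C=CC[Sn](CCCC)(CCCC)CCCC
Why: Stille coupling of the aryl bromide with the allylstannane runs under neutral conditions that tolerate the free phenol and should not move the terminal double bond into conjugation.

Step 14
Reactants: 16 (2S,3S)-5-allyl-3-methyl-2-(3,4,5-trimethoxyphenyl)-2,3-dihydrobenzofuran-6-ol
Product: 17 (2S,3S,5R)-5-allyl-5-hydroxy-3-methyl-2-(3,4,5-trimethoxyphenyl)-2,3-dihydrobenzofuran-6(5H)-one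
Conditions: (R)-2,2'-diiodyl-1,1'-binaphthalene (1.0 equiv, made beforehand from the commercial diiodide and dimethyldioxirane), CH2Cl2, -40 to 0 °C; aq. NaHCO3; crude product taken on at once
Reagents that add atoms: (R)-2,2'-diiodyl-1,1'-binaphthalene, O=I(=O)c1ccc2ccccc2c1-c1c(I(=O)=O)ccc2ccccc12
Why: Hydroxylative phenol dearomatisation by a pentavalent-iodine (iodyl) arene, in which the phenol oxygen binds to iodine and an iodyl oxygen is passed intramolecularly to the more electron-rich ortho carbon C5 (alkylated and para to O1) in preference to C7, should give the 6-alkyl-6-hydroxycyclohexa-2,4-dienone, the C2-symmetric biaryl backbone of the reagent directing the oxygen to the C5 face anti to the C2 aryl group and so setting C5 as R.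

Step 15
Reactants: 17 (2S,3S,5R)-5-allyl-5-hydroxy-3-methyl-2-(3,4,5-trimethoxyphenyl)-2,3-dihydrobenzofuran-6(5H)-one
Product: 18 (2S,3S,5R)-5-allyl-5-methoxy-3-methyl-2-(3,4,5-trimethoxyphenyl)-2,3-dihydrobenzofuran-6(5H)-one
Conditions: MeI (excess), Ag2O, 4 Å molecular sieves, CH2Cl2, rt, dark
Reagents that add atoms: iodomethane, CI
Why: Purdie-type O-methylation with MeI and Ag2O etherifies the comparatively acidic tertiary alpha-ketol hydroxyl without strong base, which avoids an alpha-ketol shift, and without a hard alkylating agent, which avoids O-alkylation of the vinylogous ester, and as the C5–O bond is not broken the C5 configuration is kept.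

Compound list
1 | 4-bromo-2,6-dimethoxyphenol | COc1cc(Br)cc(OC)c1O | starting material
2 | 2-(benzyloxy)-5-bromo-1,3-dimethoxybenzene | COc1cc(Br)cc(OC)c1OCc1ccccc1 | intermediate
3 | 2-(benzyloxy)-1,3-dimethoxy-5-(prop-1-yn-1-yl)benzene | CC#Cc1cc(OC)c(OCc2ccccc2)c(OC)c1 | intermediate
4 | 2-[(Z)-1-(4-(benzyloxy)-3,5-dimethoxyphenyl)prop-1-en-2-yl]-4,4,5,5-tetramethyl-1,3,2-dioxaborolane | C/C(B1OC(C)(C)C(C)(C)O1)=C\c1cc(OC)c(OCc2ccccc2)c(OC)c1 | intermediate
5 | 4-bromobenzene-1,3-diol (4-bromoresorcinol) | Oc1ccc(Br)c(O)c1 | starting material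
6 | 2-bromo-5-[(triisopropylsilyl)oxy]phenol | CC(C)[Si](Oc1ccc(Br)c(O)c1)(C(C)C)C(C)C | intermediate
7 | [3-(benzyloxy)-4-bromophenoxy]triisopropylsilane | CC(C)[Si](Oc1ccc(Br)c(OCc2ccccc2)c1)(C(C)C)C(C)C | intermediate
8 | {3-(benzyloxy)-4-[(E)-1-(4-(benzyloxy)-3,5-dimethoxyphenyl)prop-1-en-2-yl]phenoxy}triisopropylsilane | C/C(c1ccc(O[Si](C(C)C)(C(C)C)C(C)C)cc1OCc1ccccc1)=C\c1cc(OC)c(OCc2ccccc2)c(OC)c1 | intermediate
9 | (R)-{3-(benzyloxy)-4-[1-(4-(benzyloxy)-3,5-dimethoxyphenyl)propan-2-yl]phenoxy}triisopropylsilane | C[C@H](Cc1cc(OC)c(OCc2ccccc2)c(OC)c1)c1ccc(O[Si](C(C)C)(C(C)C)C(C)C)cc1OCc1ccccc1 | intermediate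
10 | (R)-2-[1-(4-hydroxy-3,5-dimethoxyphenyl)propan-2-yl]-5-[(triisopropylsilyl)oxy]phenol | C[C@H](Cc1cc(OC)c(O)c(OC)c1)c1ccc(O[Si](C(C)C)(C(C)C)C(C)C)cc1O | intermediate
11 | (R)-4-{2-[2-hydroxy-4-(triisopropylsilyloxy)phenyl]propylidene}-2,6-dimethoxycyclohexa-2,5-dien-1-one (p-quinone methide, not isolated) | C[C@H](C=C1C=C(OC)C(=O)C(OC)=C1)c1ccc(O[Si](C(C)C)(C(C)C)C(C)C)cc1O | intermediate
12 | 2,6-dimethoxy-4-{(2S,3S)-3-methyl-6-[(triisopropylsilyl)oxy]-2,3-dihydrobenzofuran-2-yl}phenol | C[C@H]1c2ccc(O[Si](C(C)C)(C(C)C)C(C)C)cc2O[C@@H]1c1cc(OC)c(O)c(OC)c1 | intermediate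
13 | triisopropyl{[(2S,3S)-3-methyl-2-(3,4,5-trimethoxyphenyl)-2,3-dihydrobenzofuran-6-yl]oxy}silane | C[C@H]1c2ccc(O[Si](C(C)C)(C(C)C)C(C)C)cc2O[C@@H]1c1cc(OC)c(OC)c(OC)c1 | intermediate
14 | (2S,3S)-3-methyl-2-(3,4,5-trimethoxyphenyl)-2,3-dihydrobenzofuran-6-ol | C[C@H]1c2ccc(O)cc2O[C@@H]1c1cc(OC)c(OC)c(OC)c1 | intermediate
15 | (2S,3S)-5-bromo-3-methyl-2-(3,4,5-trimethoxyphenyl)-2,3-dihydrobenzofuran-6-ol | C[C@H]1c2cc(Br)c(O)cc2O[C@@H]1c1cc(OC)c(OC)c(OC)c1 | intermediate
16 | (2S,3S)-5-allyl-3-methyl-2-(3,4,5-trimethoxyphenyl)-2,3-dihydrobenzofuran-6-ol | C[C@H]1c2cc(CC=C)c(O)cc2O[C@@H]1c1cc(OC)c(OC)c(OC)c1 | intermediate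
17 | (2S,3S,5R)-5-allyl-5-hydroxy-3-methyl-2-(3,4,5-trimethoxyphenyl)-2,3-dihydrobenzofuran-6(5H)-one | C=CC[C@@]1(O)C=C2C(=CC1=O)O[C@H](c1cc(OC)c(OC)c(OC)c1)[C@H]2C | intermediate
18 | (2S,3S,5R)-5-allyl-5-methoxy-3-methyl-2-(3,4,5-trimethoxyphenyl)-2,3-dihydrobenzofuran-6(5H)-one | C=CC[C@@]1(OC)C=C2C(=CC1=O)O[C@H](c1cc(OC)c(OC)c(OC)c1)[C@H]2C | target

Total step count: 15. Longest linear sequence: 13 steps (steps 1–3 and 6–15); the ring A branch (steps 4 and 5) joins at step 6.

Steps most likely to fail

Step 14. The reagent may discriminate poorly between the two faces at C5 on this already chiral substrate, some oxygen may be delivered to C7, and the freshly formed quinol may dimerise by [4+2] cycloaddition before it is capped. The fallback forms the C5–allyl bond instead of the C5–O bond and sets out from 14, so that steps 12 and 13 are not needed. Oxidation of 14 with 2-iodoxybenzoic acid in DMF should oxygenate the ortho position para to O1 and give the ortho-quinone (2S,3S)-3-methyl-2-(3,4,5-trimethoxyphenyl)-2,3-dihydrobenzofuran-5,6-dione F1. Barbier allylation with indium metal and allyl bromide in THF/H2O should add to the C5 carbonyl, the C6 carbonyl being deactivated as a vinylogous ester. This gives 17 together with its C5 epimer (2S,3S,5S)-5-allyl-5-hydroxy-3-methyl-2-(3,4,5-trimethoxyphenyl)-2,3-dihydrobenzofuran-6(5H)-one F2, which is a diastereomer and is removed by chromatography. The route is rejoined at 17.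

Step 15. Etherification of the hindered tertiary hydroxyl may be slow, leaving time for an alpha-ketol rearrangement or for dimerisation of the dienone. The fallback never passes through the free quinol. It sets out from 16 and treats the phenol with PhI(OAc)2 in methanol at 0 °C, a methoxylative dearomatisation in which methanol attacks the oxidised ring at the allyl-bearing ortho carbon. This should give 18 directly, accompanied by its C5 epimer (2S,3S,5S)-5-allyl-5-methoxy-3-methyl-2-(3,4,5-trimethoxyphenyl)-2,3-dihydrobenzofuran-6(5H)-one F3, which is separated by chromatography. The route is rejoined at 18.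

Step 9. The quinone methide may tautomerise to the hydroxystilbene before it cyclises, which would erase the C3 configuration, or the product may be oxidised a second time and aromatise. The fallback reaches the same benzylic electrophile without an oxidant and sets out from 8. Asymmetric hydroboration with monoisopinocampheylborane followed by NaBO3 oxidation places the hydroxyl on the less substituted alkene carbon and sets C3 by syn addition. This gives (1S,2S)-1-[4-(benzyloxy)-3,5-dimethoxyphenyl]-2-[2-(benzyloxy)-4-(triisopropylsilyloxy)phenyl]propan-1-ol F4. Neutral hydrogenolysis (H2, Pd/C, EtOAc) then gives (1S,2S)-1-(4-hydroxy-3,5-dimethoxyphenyl)-2-[2-hydroxy-4-(triisopropylsilyloxy)phenyl]propan-1-ol F5. Catalytic p-toluenesulfonic acid in CH2Cl2 at 0 °C ionises the benzylic alcohol and the ring A hydroxyl closes ring B trans to the methyl group. The route is rejoined at 12.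

Further compounds
F1 | step 14 | (2S,3S)-3-methyl-2-(3,4,5-trimethoxyphenyl)-2,3-dihydrobenzofuran-5,6-dione | C[C@H]1C2=CC(=O)C(=O)C=C2O[C@@H]1c1cc(OC)c(OC)c(OC)c1
F2 | step 14 | (2S,3S,5S)-5-allyl-5-hydroxy-3-methyl-2-(3,4,5-trimethoxyphenyl)-2,3-dihydrobenzofuran-6(5H)-one | C=CC[C@]1(O)C=C2C(=CC1=O)O[C@H](c1cc(OC)c(OC)c(OC)c1)[C@H]2C
F3 | step 15 | (2S,3S,5S)-5-allyl-5-methoxy-3-methyl-2-(3,4,5-trimethoxyphenyl)-2,3-dihydrobenzofuran-6(5H)-one | C=CC[C@]1(OC)C=C2C(=CC1=O)O[C@H](c1cc(OC)c(OC)c(OC)c1)[C@H]2C
F4 | step 9 | (1S,2S)-1-[4-(benzyloxy)-3,5-dimethoxyphenyl]-2-[2-(benzyloxy)-4-(triisopropylsilyloxy)phenyl]propan-1-ol | C[C@H]([C@H](O)c1cc(OC)c(OCc2ccccc2)c(OC)c1)c1ccc(O[Si](C(C)C)(C(C)C)C(C)C)cc1OCc1ccccc1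
F5 | step 9 | (1S,2S)-1-(4-hydroxy-3,5-dimethoxyphenyl)-2-[2-hydroxy-4-(triisopropylsilyloxy)phenyl]propan-1-ol | C[C@H]([C@H](O)c1cc(OC)c(O)c(OC)c1)c1ccc(O[Si](C(C)C)(C(C)C)C(C)C)cc1O
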